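**Plan**
- The target is an achiral benzene ring with C1-OH, C3-heptadecyl, C4-OMe and C5-OMe; C2 and C6 are CH.
- Enabling feature: C1-OH and C4-OMe are para. The contiguous ring atoms C1, C6, C5 and C4 (bearing O, H, OMe, OMe) form the four-carbon skeleton of a methyl semisquarate adduct. C2 and C3 with the C17 chain form a 1,1-disubstituted vinyl unit.
- Cuts, in order: ring bond C1–C2 (retro-6π, then retro-4π back to a cyclobutenone); bond C3–C4 together with the C4 O–CH3 bond (vinyllithium plus dione carbonyl, then methylation); and the bond between the first and second carbon of the side chain (allylic bromide plus Grignard reagent).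
- Forward: the C16 Grignard reagent is joined to 2,3-dibromopropene, and dimethyl squarate is trimmed to methyl semisquarate. The two halves are united and O-methylated in one flask. The benzene ring, the only ring of the target, arises last by thermal expansion of the four-membered ring.
- Stereochemistry: none in the target. The carbinol centre of the reduced squarate and the quaternary cyclobutenone carbon are racemic and both are erased, so only the torquoselectivity of the ring opening matters.

Key step: step 5

Assumption: C1–C6 are the phenol locants (C1 bears OH), locants in four-membered rings are called cyclobutenone locants, and racemic intermediates suffice because the target is achiral.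

Step 1
Reactants: 1 1-bromohexadecane; 2 2,3-dibromopropene
Product: 4 2-bromononadec-1-ene, via hexadecylmagnesium bromide 3 (not isolated)
Conditions: Mg, THF, 50 °C; then add slowly to 2 (1.2 equiv), THF, 0 °C to rt
Reagents that add atoms: none
Why: Grignard formation followed by uncatalysed allylic substitution, the classical entry to 2-bromo-1-alkenes: the primary alkylmagnesium bromide displaces the allylic bromide of 2 (direct and allylically transposed attack give the same product), the vinylic C–Br bond stays inert, and slow addition of 3 to excess 2 keeps homocoupling low.

Step 2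
Reactants: 5 dimethyl squarate (3,4-dimethoxycyclobut-3-ene-1,2-dione)
Product: 6 4-hydroxy-2,3-dimethoxycyclobut-2-en-1-one (racemic)
Conditions: LiAlH(OtBu)3 (1.05 equiv), THF, −78 to −20 °C; cold 1 M HCl work-up
Reagents that add atoms: none
Why: Chemoselective 1,2-carbonyl reduction with a hindered alkoxyaluminium hydride: one hydride goes to one of the two equivalent carbonyl groups of the symmetrical squarate, the resulting aluminium alkoxide shields the remaining vinylogous ester carbonyl from a second reduction, and the new carbinol centre is racemic and disappears in step 3.

Step 3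
Reactants: 6 4-hydroxy-2,3-dimethoxycyclobut-2-en-1-one
Product: 7 3-methoxycyclobut-3-ene-1,2-dione (methyl semisquarate)
Conditions: conc. HCl (cat.), CH2Cl2, rt
Reagents that add atoms: none
Why: Acid-catalysed 1,3-transposition and hemiketal collapse, the standard conversion of squarate 1,2-adducts into cyclobutenediones: ionisation of the hydroxyl at cyclobutenone C4 gives a cyclobutenyl cation stabilised by the C2 methoxy group, the liberated water returns at C2 and methanol is expelled, so the net change is loss of MeOH and the ring CH of the semisquarate is in place.

Step 4
Reactants: 4 2-bromononadec-1-ene; 7 3-methoxycyclobut-3-ene-1,2-dione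
Product: 10 3,4-dimethoxy-4-(nonadec-1-en-2-yl)cyclobut-2-en-1-one (racemic), via nonadec-1-en-2-yllithium 8 (not isolated), via lithium alkoxide adduct 9 (not isolated)
Conditions: 4, t-BuLi (2.0 equiv), Et2O–pentane (dilute), −78 to −40 °C; cannulate into 7, THF, −78 °C; MeOTf (1.5 equiv), −78 to 0 °C
Reagents that add atoms: methyl trifluoromethanesulfonate, COS(=O)(=O)C(F)(F)F
Why: Lithium–bromine exchange, carbonyl 1,2-addition and alkoxide O-alkylation in one flask: in 7 the carbonyl next to the ring CH belongs to the vinylogous ester O=C–CH=C–OMe and is deactivated, so the vinyllithium attacks the ketone-like carbonyl next to the methoxy-bearing carbon, as is general for 3-alkoxycyclobutenediones, and the hard electrophile MeOTf caps the tertiary alkoxide at low temperature; the quaternary centre forms as a racemate, which is immaterial because it is flattened in step 5.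

Step 5
Reactants: 10 3,4-dimethoxy-4-(nonadec-1-en-2-yl)cyclobut-2-en-1-one
Product: 13 3-heptadecyl-4,5-dimethoxyphenol (target), via dienylketene 11 (not isolated), via cyclohexa-2,4-dienone 12 (not isolated)
Conditions: PhMe (0.02 M, degassed), 110 °C, Ar
Reagents that add atoms: none
Why: Heating breaks the cyclobutenone C1–C4 σ-bond in a conrotatory 4π electrocyclic opening to the (Z)-dienylketene 11, in which the ketene carbon (future C1) and the terminal =CH2 of the nonadecenyl group (future C2) lie within bonding distance. A thermal disrotatory 6π electrocyclisation then forms the C1–C2 bond and closes the six-membered carbocycle as dienone 12, whose C2 methylene enolises irreversibly to phenol 13. This is the Moore rearrangement of a 4-alkenyl-4-alkoxycyclobutenone to a hydroquinone monoether, an established reaction class. No stereocentre is created, and the racemic quaternary carbon of 10 becomes the sp2 carbon C4. The selectivity required is torquoselectivity: the methoxy group on the breaking carbon, a lone-pair donor, rotates outward and sends the alkenyl group inward toward the ketene, and because ring opening is reversible while aromatisation is not, any ketene of the wrong geometry returns to 10 and is funnelled to 13. The substitution pattern needs no further control because every ring atom already carries its final substituent in 10, and the pre-installed methyl ether delivers C4-OMe and C1-OH already differentiated.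

**Compound list**
1 | 1-bromohexadecane | CCCCCCCCCCCCCCCCBr | starting material
2 | 2,3-dibromopropene | C=C(Br)CBr | starting material
3 | hexadecylmagnesium bromide | CCCCCCCCCCCCCCCC[Mg]Br | intermediate
4 | 2-bromononadec-1-ene | C=C(Br)CCCCCCCCCCCCCCCCC | intermediate
5 | dimethyl squarate (3,4-dimethoxycyclobut-3-ene-1,2-dione) | COC1=C(OC)C(=O)C1=O | starting material
6 | 4-hydroxy-2,3-dimethoxycyclobut-2-en-1-one (racemic) | COC1=C(OC)C(O)C1=O | intermediate
7 | 3-methoxycyclobut-3-ene-1,2-dione (methyl semisquarate) | COC1=CC(=O)C1=O | intermediate
8 | nonadec-1-en-2-yllithium | [Li]C(=C)CCCCCCCCCCCCCCCCC | intermediate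
9 | lithium 2-methoxy-1-(nonadec-1-en-2-yl)-4-oxocyclobut-2-en-1-olate (racemic) | [Li+].[O-]C1(C(=C)CCCCCCCCCCCCCCCCC)C(OC)=CC1=O | intermediate
10 | 3,4-dimethoxy-4-(nonadec-1-en-2-yl)cyclobut-2-en-1-one (racemic) | COC1=CC(=O)C1(OC)C(=C)CCCCCCCCCCCCCCCCC | intermediate
11 | (3Z)-3,4-dimethoxy-5-methylidenedocosa-1,3-dien-1-one (dienylketene) | O=C=C/C(OC)=C(OC)\C(=C)CCCCCCCCCCCCCCCCC | intermediate
12 | 5-heptadecyl-3,4-dimethoxycyclohexa-2,4-dien-1-one | O=C1C=C(OC)C(OC)=C(CCCCCCCCCCCCCCCCC)C1 | intermediate
13 | 3-heptadecyl-4,5-dimethoxyphenol | CCCCCCCCCCCCCCCCCc1cc(O)cc(OC)c1OC | target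

Total step count: 5
Longest linear sequence: 4 steps (5 → 6 → 7 → 10 → 13). The chain branch 1 → 4 joins at step 4.

**Steps most likely to fail**

1. **Step 4.**
   - The vinyllithium may attack the vinylogous ester carbonyl or the unsubstituted ring carbon in competition with the wanted 1,2-addition. Methyl transfer to the hindered tertiary alkoxide may also lag behind its retro-addition or ring cleavage as the mixture warms.
   - The fallback sets out from 9 and returns at 10 by uncoupling C–C bond formation from O-methylation. The cold mixture is protonated with AcOH in THF at −78 °C to give 4-hydroxy-3-methoxy-4-(nonadec-1-en-2-yl)cyclobut-2-en-1-one F1. This is freed from isomeric adducts by chromatography without heating. The neutral tertiary alcohol is then converted into 10 by Purdie methylation (MeI, Ag2O, MeCN, rt, dark), so no free alkoxide is ever warmed.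

2. **Step 3.**
   - The vinylogous methyl ester may be hydrolysed further under the acidic conditions, and the resulting strong, water-soluble acid would be lost on work-up.
   - The fallback sets out from 6 and returns at 7 by accepting the hydrolysis and re-installing the methyl group. Compound 6 is hydrolysed completely with aqueous HCl and evaporated to dryness to give 3-hydroxycyclobut-3-ene-1,2-dione F2. This is esterified with HC(OMe)3 in MeOH at reflux, the method by which squaric acid itself is converted into its dimethyl ester, to give 7 under anhydrous conditions.

3. **Step 5.**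
   - The dienylketene may be intercepted by the phenol already formed or by moisture, or may oligomerise at practical concentration. The electron-rich phenol may also be oxidised by air at 110 °C.
   - The fallback sets out from 3 and returns at 13, using a purchased benzene ring instead of building one.
   - Reagent 3 is added to commercial 2,3-dimethoxybenzaldehyde (THF, 0 °C; dilute HCl quench) to give 1-(2,3-dimethoxyphenyl)heptadecan-1-ol F3.
   - Benzylic hydrogenolysis (H2, Pd/C, AcOH) gives 1-heptadecyl-2,3-dimethoxybenzene F4.
   - Sterically governed C–H borylation ([Ir(OMe)(cod)]2, 4,4'-di-tert-butyl-2,2'-bipyridine, B2pin2, THF, 80 °C) functionalises the only ring C–H without an ortho neighbour. It gives 2-(3-heptadecyl-4,5-dimethoxyphenyl)-4,4,5,5-tetramethyl-1,3,2-dioxaborolane F5.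
   - Oxidation with H2O2/NaOH gives 13.

**Further compounds**
F1 | step 4 | 4-hydroxy-3-methoxy-4-(nonadec-1-en-2-yl)cyclobut-2-en-1-one (racemic) | COC1=CC(=O)C1(O)C(=C)CCCCCCCCCCCCCCCCC
F2 | step 3 | 3-hydroxycyclobut-3-ene-1,2-dione (semisquaric acid) | OC1=CC(=O)C1=O
F3 | step 5 | 1-(2,3-dimethoxyphenyl)heptadecan-1-ol (racemic) | CCCCCCCCCCCCCCCCC(O)c1cccc(OC)c1OC
F4 | step 5 | 1-heptadecyl-2,3-dimethoxybenzene | CCCCCCCCCCCCCCCCCc1cccc(OC)c1OC
F5 | step 5 | 2-(3-heptadecyl-4,5-dimethoxyphenyl)-4,4,5,5-tetramethyl-1,3,2-dioxaborolane | CCCCCCCCCCCCCCCCCc1cc(B2OC(C)(C)C(C)(C)O2)cc(OC)c1OC
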